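**Retrosynthetic overview**
1. Target 17 ← desilylation, acetylation and equatorial hydride delivery ← cis-oxan-4-one 14 ← dihydropyranone 13 ← flat 4H-pyran-4-one 11. The three stereocentres are put onto the planar ring by three successive reductions: C6 by an asymmetric copper hydride, C2 by hydrogenation, C4 by LiBH(s-Bu)3.
2. Pyranone 11 ← [4+2] of aroylketene 9 (O1, C2, C3, C4) with 2-methoxy-1-alkene 8 (C5, C6). Bonds C4–C5 and O1–C6 form in one event.
3. Enabling feature: in the oxane ring, O1–C2(aryl)–C3–C4(OAc) is a four-atom chain with oxygen at both ends, and C6 is an O-bearing carbon next to the CH2 group C5. The ring is therefore the hexahydro form of a 2-aryl-6-alkyl-4H-pyran-4-one, that is an aroylketene plus the enol ether of a methyl ketone.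
4. 9 ← acyl Meldrum's acid 5 ← acid 1 and Meldrum's acid 4; 8 ← ester 6 by carbonyl methylenation. Only one ring, the pyran, is made (step 5); both benzene rings are bought.

Key step: step 5

Remark: oxane numbering of the target is used for ring atoms throughout (O1, C2 aryl, C4 acetoxy, C6 arylethyl). TBS = tert-butyldimethylsilyl, TBSO = tert-butyldimethylsilyloxy. The phenols are carried as TBS ethers because benzyl ethers would be cleaved in step 7.

**Step 1**
Reactants: 1 3,4-dihydroxy-5-methoxybenzoic acid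
Product: 3 3,4-bis(TBSO)-5-methoxybenzoic acid, via silyl ester 2 (not isolated)
Conditions: TBSCl (3.5 equiv), imidazole, DMF, rt; then AcOH/THF/H2O, rt
Reagents that add atoms: tert-butyldimethylsilyl chloride, CC(C)(C)[Si](C)(C)Cl
Why: Silylation with TBSCl/imidazole covers both phenols and the acid, and aqueous acetic acid then hydrolyses only the silyl ester, which is far more labile than an aryl silyl ether.

**Step 2**
Reactants: 3 3,4-bis(TBSO)-5-methoxybenzoic acid; 4 Meldrum's acid (2,2-dimethyl-1,3-dioxane-4,6-dione)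
Product: 5 5-{[3,4-bis(TBSO)-5-methoxyphenyl](hydroxy)methylidene}-2,2-dimethyl-1,3-dioxane-4,6-dione (aroyl Meldrum's acid, enol form)
Conditions: DCC, DMAP (1.2 equiv), CH2Cl2, 0 °C to rt; cold aq. KHSO4 wash
Reagents that add atoms: none
Why: Carbodiimide/DMAP activation of the acid and C-acylation of Meldrum's acid is the standard route to enolised acyl Meldrum's acids, which are storable precursors of acylketenes.

**Step 3**
Reactants: 6 methyl 3-(4-hydroxy-3-methoxyphenyl)propanoate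
Product: 7 methyl 3-[4-(TBSO)-3-methoxyphenyl]propanoate
Conditions: TBSCl, imidazole, DMF, rt
Reagents that add atoms: tert-butyldimethylsilyl chloride, CC(C)(C)[Si](C)(C)Cl
Why: Standard silylation of a phenol.

**Step 4**
Reactants: 7 methyl 3-[4-(TBSO)-3-methoxyphenyl]propanoate
Product: 8 tert-butyl[2-methoxy-4-(3-methoxybut-3-en-1-yl)phenoxy]dimethylsilane (the 2-methoxy-1-alkene)
Conditions: Cp2TiMe2 (2.5 equiv), toluene, 70 °C, dark; filtration through basic Al2O3
Reagents that add atoms: dimethyltitanocene (Cp2TiMe2), [CH3-].[CH3-].[Ti+4].c1cc[cH-]c1.c1cc[cH-]c1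
Why: Petasis methylenation converts the ester carbonyl into C=CH2 through Cp2Ti=CH2 ([2+2] then cycloreversion), so the enol ether double bond is terminal by construction and no regioisomer can form.

**Step 5**
Reactants: 5 aroyl Meldrum's acid; 8 2-methoxy-1-alkene
Product: 11 2-[3,4-bis(TBSO)-5-methoxyphenyl]-6-{2-[4-(TBSO)-3-methoxyphenyl]ethyl}-4H-pyran-4-one, via aroylketene 9 (not isolated), via methoxy ketal 10 (not isolated)
Conditions: 8 (1.5 equiv), toluene, 100 °C, slow addition of 5; then TsOH·H2O (10 mol%), 25–40 °C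
Reagents that add atoms: none
Why: Heating 5 expels acetone and CO2 and leaves aroylketene 9, an electron-poor 1-oxadiene (O=C(Ar)–CH=C=O) that should be trapped by the electron-rich 1,1-disubstituted enol ether 8 faster than it dimerises. Both bonds form in one inverse-electron-demand hetero-Diels–Alder event, asynchronous to the point of a zwitterion: the nucleophilic CH2 of 8 (C5) adds to the ketene carbon (C4) and the aroyl oxygen (O1) closes onto the methoxy-bearing carbon (C6). The closest known reaction type is the [4+2] cycloaddition of thermally generated acylketenes (from acyl Meldrum's acids or 1,3-dioxin-4-ones) with vinyl ethers, which gives 2-alkoxy-2,3-dihydro-4H-pyran-4-ones and, after acid-induced loss of the alcohol, 4-pyranones. The single new ring, the pyranone, is closed by the cycloaddition itself (in the stepwise limit a 6-exo-trig capture of the oxocarbenium carbon by the enolate oxygen), and TsOH then eliminates methanol from ketal 10. No stereocentre survives the step: C6 of 10 is a racemic ketal carbon that is flattened on purpose, and the three stereocentres are set later on the planar ring. The step needs regioselectivity only, which is secured by the polarity of both partners (the ketene carbon is the only strong electrophile, the terminal CH2 the only nucleophilic carbon of 8) and by the terminal position of the enol ether double bond fixed in step 4.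

**Step 6**
Reactants: 11 2-aryl-6-(arylethyl)-4H-pyran-4-one
Product: 13 (2S)-6-[3,4-bis(TBSO)-5-methoxyphenyl]-2-{2-[4-(TBSO)-3-methoxyphenyl]ethyl}-2,3-dihydro-4H-pyran-4-one (stereocentre = C6 of the target), via silyl dienol ether 12 (not isolated)
Conditions: Cu(OAc)2·H2O (5 mol%), (R)-DTBM-SEGPHOS (5.5 mol%), (EtO)2MeSiH (1.5 equiv), toluene, no alcohol additive, 0 °C to rt; then 1 M HCl/THF, 0 °C
Reagents that add atoms: none
Why: Proposed new method: a bisphosphine-ligated copper hydride is expected to deliver hydride to the β-carbon of the alkyl-substituted enone arm (C6), because the other β-carbon (C2) is deactivated and shielded by conjugation with the electron-rich aryl ring; the copper enolate is silylated by the silane to dienol ether 12, which is no longer an acceptor, so reduction stops after one hydride; the ligand controls the face at C6 (the first run has to show whether the R or the S ligand gives 2S, and the other antipode is used if needed); the closest known reaction type is the copper-hydride-catalysed asymmetric 1,4-reduction of 2-substituted chromones (benzo-fused 4-pyranones) and of β,β-disubstituted cyclic enones.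

**Step 7**
Reactants: 13 (2S)-6-aryl-2-(arylethyl)-2,3-dihydro-4H-pyran-4-one
Product: 14 (2S,6S)-2-[3,4-bis(TBSO)-5-methoxyphenyl]-6-{2-[4-(TBSO)-3-methoxyphenyl]ethyl}oxan-4-one (2,6-cis)
Conditions: H2 (1 atm), 10% Pd/C, EtOAc, rt
Reagents that add atoms: none
Why: Heterogeneous syn-hydrogenation of the remaining vinylogous-ester double bond should place the new C2–H on the face of the C6–H, giving the diequatorial 2,6-cis ketone as is usual for 2,6-disubstituted 2,3-dihydro-4H-pyran-4-ones; aryl silyl ethers are inert under these conditions.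

**Step 8**
Reactants: 14 (2S,6S)-2,6-cis-oxan-4-one
Product: 15 (2S,4S,6S)-2-[3,4-bis(TBSO)-5-methoxyphenyl]-6-{2-[4-(TBSO)-3-methoxyphenyl]ethyl}oxan-4-ol (4-OH axial, trans to both ring substituents)
Conditions: LiBH(s-Bu)3, THF, −78 °C; H2O quench
Reagents that add atoms: none
Why: The bulky hydride attacks the chair ketone from the equatorial direction and should give the axial (4S) alcohol, the standard outcome for 2,6-cis-disubstituted oxan-4-ones.

**Step 9**
Reactants: 15 (2S,4S,6S)-oxan-4-ol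
Product: 16 (2S,4S,6S)-2-[3,4-bis(TBSO)-5-methoxyphenyl]-6-{2-[4-(TBSO)-3-methoxyphenyl]ethyl}oxan-4-yl acetate
Conditions: Ac2O, pyridine, DMAP (cat.), CH2Cl2, rt
Reagents that add atoms: acetic anhydride, CC(=O)OC(C)=O
Why: DMAP-catalysed O-acylation of the secondary alcohol proceeds with retention at C4.

**Step 10**
Reactants: 16 tris-TBS acetate
Product: 17 (2S,4S,6S)-2-(3,4-dihydroxy-5-methoxyphenyl)-6-[2-(4-hydroxy-3-methoxyphenyl)ethyl]oxan-4-yl acetate (target)
Conditions: TBAF/AcOH (1:1, 3.6 equiv each), THF, 0 °C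
Reagents that add atoms: none
Why: Fluoride cleaves the three aryl silyl ethers, and the acetic acid buffer keeps the medium non-basic so that the acetate and the free catechol should survive.

**Compound list**
1 | 3,4-dihydroxy-5-methoxybenzoic acid | COc1cc(C(=O)O)cc(O)c1O | starting material
2 | tert-butyldimethylsilyl 3,4-bis(TBSO)-5-methoxybenzoate (not isolated) | COc1cc(C(=O)O[Si](C)(C)C(C)(C)C)cc(O[Si](C)(C)C(C)(C)C)c1O[Si](C)(C)C(C)(C)C | intermediate
3 | 3,4-bis(TBSO)-5-methoxybenzoic acid | COc1cc(C(=O)O)cc(O[Si](C)(C)C(C)(C)C)c1O[Si](C)(C)C(C)(C)C | intermediate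
4 | Meldrum's acid (2,2-dimethyl-1,3-dioxane-4,6-dione) | CC1(C)OC(=O)CC(=O)O1 | starting material
5 | 5-{[3,4-bis(TBSO)-5-methoxyphenyl](hydroxy)methylidene}-2,2-dimethyl-1,3-dioxane-4,6-dione | COc1cc(C(O)=C2C(=O)OC(C)(C)OC2=O)cc(O[Si](C)(C)C(C)(C)C)c1O[Si](C)(C)C(C)(C)C | intermediate
6 | methyl 3-(4-hydroxy-3-methoxyphenyl)propanoate | COC(=O)CCc1ccc(O)c(OC)c1 | starting material
7 | methyl 3-[4-(TBSO)-3-methoxyphenyl]propanoate | COC(=O)CCc1ccc(O[Si](C)(C)C(C)(C)C)c(OC)c1 | intermediate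
8 | tert-butyl[2-methoxy-4-(3-methoxybut-3-en-1-yl)phenoxy]dimethylsilane | C=C(OC)CCc1ccc(O[Si](C)(C)C(C)(C)C)c(OC)c1 | intermediate
9 | 3-[3,4-bis(TBSO)-5-methoxyphenyl]-3-oxoprop-1-en-1-one (aroylketene, not isolated) | COc1cc(C(=O)C=C=O)cc(O[Si](C)(C)C(C)(C)C)c1O[Si](C)(C)C(C)(C)C | intermediate
10 | racemic 6-[3,4-bis(TBSO)-5-methoxyphenyl]-2-methoxy-2-{2-[4-(TBSO)-3-methoxyphenyl]ethyl}-2,3-dihydro-4H-pyran-4-one (not isolated) | COC1(CCc2ccc(O[Si](C)(C)C(C)(C)C)c(OC)c2)CC(=O)C=C(c2cc(OC)c(O[Si](C)(C)C(C)(C)C)c(O[Si](C)(C)C(C)(C)C)c2)O1 | intermediate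
11 | 2-[3,4-bis(TBSO)-5-methoxyphenyl]-6-{2-[4-(TBSO)-3-methoxyphenyl]ethyl}-4H-pyran-4-one | O=C1C=C(CCc2ccc(O[Si](C)(C)C(C)(C)C)c(OC)c2)OC(c2cc(OC)c(O[Si](C)(C)C(C)(C)C)c(O[Si](C)(C)C(C)(C)C)c2)=C1 | intermediate
12 | (2S)-6-[3,4-bis(TBSO)-5-methoxyphenyl]-4-[diethoxy(methyl)silyloxy]-2-{2-[4-(TBSO)-3-methoxyphenyl]ethyl}-2H-pyran (not isolated) | COc1cc(CC[C@H]2C=C(O[Si](C)(OCC)OCC)C=C(c3cc(O[Si](C)(C)C(C)(C)C)c(O[Si](C)(C)C(C)(C)C)c(OC)c3)O2)ccc1O[Si](C)(C)C(C)(C)C | intermediate
13 | (2S)-6-[3,4-bis(TBSO)-5-methoxyphenyl]-2-{2-[4-(TBSO)-3-methoxyphenyl]ethyl}-2,3-dihydro-4H-pyran-4-one | COc1cc(CC[C@H]2CC(=O)C=C(c3cc(O[Si](C)(C)C(C)(C)C)c(O[Si](C)(C)C(C)(C)C)c(OC)c3)O2)ccc1O[Si](C)(C)C(C)(C)C | intermediate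
14 | (2S,6S)-2-[3,4-bis(TBSO)-5-methoxyphenyl]-6-{2-[4-(TBSO)-3-methoxyphenyl]ethyl}oxan-4-one | COc1cc(CC[C@H]2CC(=O)C[C@@H](c3cc(O[Si](C)(C)C(C)(C)C)c(O[Si](C)(C)C(C)(C)C)c(OC)c3)O2)ccc1O[Si](C)(C)C(C)(C)C | intermediate
15 | (2S,4S,6S)-2-[3,4-bis(TBSO)-5-methoxyphenyl]-6-{2-[4-(TBSO)-3-methoxyphenyl]ethyl}oxan-4-ol | COc1cc(CC[C@H]2C[C@H](O)C[C@@H](c3cc(O[Si](C)(C)C(C)(C)C)c(O[Si](C)(C)C(C)(C)C)c(OC)c3)O2)ccc1O[Si](C)(C)C(C)(C)C | intermediate
16 | (2S,4S,6S)-2-[3,4-bis(TBSO)-5-methoxyphenyl]-6-{2-[4-(TBSO)-3-methoxyphenyl]ethyl}oxan-4-yl acetate | COc1cc(CC[C@H]2C[C@H](OC(C)=O)C[C@@H](c3cc(O[Si](C)(C)C(C)(C)C)c(O[Si](C)(C)C(C)(C)C)c(OC)c3)O2)ccc1O[Si](C)(C)C(C)(C)C | intermediate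
17 | (2S,4S,6S)-2-(3,4-dihydroxy-5-methoxyphenyl)-6-[2-(4-hydroxy-3-methoxyphenyl)ethyl]oxan-4-yl acetate | COc1cc(CC[C@H]2C[C@H](OC(C)=O)C[C@@H](c3cc(O)c(O)c(OC)c3)O2)ccc1O | target

**Step count**
Total: 10 steps. Longest linear sequence: 8 steps (1 → 3 → 5 → 11 → 13 → 14 → 15 → 16 → 17).

**Steps most likely to fail**

Step 6 (proposed new method). Hydride transfer may fail to discriminate between the two enone arms or between the two faces of C6, which would lower the enantiomeric purity of 13, or 1,2-reduction may compete. The fallback replaces asymmetric catalysis by a resolution with known chemistry and sets out from 11. Hydrogenation of both ring double bonds (H2, Pd/C, EtOAc) should give the racemic 2,6-cis-oxan-4-one F1, and LiBH(s-Bu)3 should reduce it to the racemic axial alcohol F2. Esterification with (S)-2-methoxy-2-phenylacetic acid (DCC, DMAP) gives two diastereomers: the (S)-O-methylmandelate of the (2S,4S,6S)-alcohol F3 and the (S)-O-methylmandelate of the (2R,4R,6R)-alcohol F4. These are separated by chromatography and F4 is discarded. Cleavage of F3 with DIBAL-H (CH2Cl2, −78 °C) returns to the route at 15.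

Step 5. The acidic enol 5 may protonate enol ether 8 before the ketene is released, leading to double-bond migration or hydrolysis, or the ketene may dimerise. The fallback assembles the open-chain triketone by enolate chemistry instead of cycloaddition and sets out from 3 and 7. Acid 3 is activated with carbonyldiimidazole to the 1-aroylimidazole F5 (not isolated), which acylates the lithium enolate of acetone (excess, THF, −78 °C) to give the 1-arylbutane-1,3-dione F6. The dianion of F6 (2.2 equiv LDA) is acylated at its terminal carbon by ester 7 to give the 1,3,5-triketone F7. TsOH in warm toluene cyclodehydrates F7 to pyranone 11, where the route is rejoined.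

Step 7. Hydrogen uptake by the deactivated vinylogous-ester double bond may be slow, and prolonged exposure may then cause hydrogenolysis of the benzylic C2–O1 bond or incomplete facial selectivity. The fallback uses homogeneous conjugate hydride transfer instead of heterogeneous hydrogenation and sets out from 13. An achiral copper hydride (Cu(OAc)2·H2O, 1,2-bis(diphenylphosphino)benzene, (EtO)2MeSiH, toluene) should add hydride to C2 along the axial trajectory, which leaves the aryl group equatorial and cis to the C6 side chain, and gives the cis-configured silyl enol ether F8. Brief treatment with 1 M HCl/THF returns to the route at 14.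

**Further compounds**
F1 | step 6 | racemic 2,6-cis-2-[3,4-bis(TBSO)-5-methoxyphenyl]-6-{2-[4-(TBSO)-3-methoxyphenyl]ethyl}oxan-4-one (both enantiomers) | COc1cc(CC[C@H]2CC(=O)C[C@@H](c3cc(O[Si](C)(C)C(C)(C)C)c(O[Si](C)(C)C(C)(C)C)c(OC)c3)O2)ccc1O[Si](C)(C)C(C)(C)C.COc1cc(CC[C@@H]2CC(=O)C[C@H](c3cc(O[Si](C)(C)C(C)(C)C)c(O[Si](C)(C)C(C)(C)C)c(OC)c3)O2)ccc1O[Si](C)(C)C(C)(C)C
F2 | step 6 | racemic (2S*,4S*,6S*)-2-[3,4-bis(TBSO)-5-methoxyphenyl]-6-{2-[4-(TBSO)-3-methoxyphenyl]ethyl}oxan-4-ol (both enantiomers) | COc1cc(CC[C@H]2C[C@H](O)C[C@@H](c3cc(O[Si](C)(C)C(C)(C)C)c(O[Si](C)(C)C(C)(C)C)c(OC)c3)O2)ccc1O[Si](C)(C)C(C)(C)C.COc1cc(CC[C@@H]2C[C@@H](O)C[C@H](c3cc(O[Si](C)(C)C(C)(C)C)c(O[Si](C)(C)C(C)(C)C)c(OC)c3)O2)ccc1O[Si](C)(C)C(C)(C)C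
F3 | step 6 | (2S,4S,6S)-2-[3,4-bis(TBSO)-5-methoxyphenyl]-6-{2-[4-(TBSO)-3-methoxyphenyl]ethyl}oxan-4-yl (S)-2-methoxy-2-phenylacetate | COc1cc(CC[C@H]2C[C@H](OC(=O)[C@@H](OC)c3ccccc3)C[C@@H](c3cc(O[Si](C)(C)C(C)(C)C)c(O[Si](C)(C)C(C)(C)C)c(OC)c3)O2)ccc1O[Si](C)(C)C(C)(C)C
F4 | step 6 | (2R,4R,6R)-2-[3,4-bis(TBSO)-5-methoxyphenyl]-6-{2-[4-(TBSO)-3-methoxyphenyl]ethyl}oxan-4-yl (S)-2-methoxy-2-phenylacetate | COc1cc(CC[C@@H]2C[C@@H](OC(=O)[C@@H](OC)c3ccccc3)C[C@H](c3cc(O[Si](C)(C)C(C)(C)C)c(O[Si](C)(C)C(C)(C)C)c(OC)c3)O2)ccc1O[Si](C)(C)C(C)(C)C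
F5 | step 5 | 1-[3,4-bis(TBSO)-5-methoxybenzoyl]imidazole | COc1cc(C(=O)n2ccnc2)cc(O[Si](C)(C)C(C)(C)C)c1O[Si](C)(C)C(C)(C)C
F6 | step 5 | 1-[3,4-bis(TBSO)-5-methoxyphenyl]butane-1,3-dione | COc1cc(C(=O)CC(C)=O)cc(O[Si](C)(C)C(C)(C)C)c1O[Si](C)(C)C(C)(C)C
F7 | step 5 | 1-[3,4-bis(TBSO)-5-methoxyphenyl]-7-[4-(TBSO)-3-methoxyphenyl]heptane-1,3,5-trione | COc1cc(CCC(=O)CC(=O)CC(=O)c2cc(O[Si](C)(C)C(C)(C)C)c(O[Si](C)(C)C(C)(C)C)c(OC)c2)ccc1O[Si](C)(C)C(C)(C)C
F8 | step 7 | (2S,6S)-2-[3,4-bis(TBSO)-5-methoxyphenyl]-4-[diethoxy(methyl)silyloxy]-6-{2-[4-(TBSO)-3-methoxyphenyl]ethyl}-3,6-dihydro-2H-pyran | COc1cc(CC[C@H]2CC(O[Si](C)(OCC)OCC)=C[C@@H](c3cc(O[Si](C)(C)C(C)(C)C)c(O[Si](C)(C)C(C)(C)C)c(OC)c3)O2)ccc1O[Si](C)(C)C(C)(C)C
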